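## Compound numbers

1 neryl acetate · 2 its remote epoxide · 3 acetoxy aldehyde · 4 ester ylide · 5 iodo ylide (in the flask) · 6 iodo enoate acetate · 7 iodo enoate alcohol · 8 iodo enoate enal · 9 prop-2-yn-1-ol · 10 its p-methoxybenzyl (PMB) ether · 11 alkenylzirconocene (in the flask) · 12 alkenylzinc (in the flask) · 13 racemic carbinol ester · 14 diol · 15 racemic silyl ether · 16 epoxy alcohol · 17 diethylphosphonoacetic acid · 18 epoxy phosphonoacetate · 19 formaldehyde · 20 α-phosphono lactone (in the flask) · 21 methylene lactone alcohol · 22 triethylsilyl ether · 23 primary alcohol · 24 aldehyde · 25 ten-membered alcohol · 26 diol · 27 angelic acid · 28 mixed anhydride (in the flask) · 29 bis-angelate · 30 allylic alcohol · 31 enal · 32 target.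

Germacrane locants are used throughout: C1=C10 (C14 on C10), C2, C3, C4(C15)=C5, C6 (lactone carbinol), C7 (ring fusion), C8, C9 (acyloxy carbons), C11, C12, C13 (lactone α-carbon, carbonyl, exo-methylene).

## Analysis of the target

The target 32 is a germacranolide: a cyclodeca-1(10),4-diene (C1–C10) fused at C6–C7 to an α-methylene-γ-butyrolactone (O, C6, C7, C11, C12, with C13 exocyclic). Both ring alkenes have their ring bonds cis (C2 and C9 cis across C1=C10, C3 and C6 cis across C4=C5); C10 carries the C14 carboxylic acid and C4 the C15 methyl group. Four contiguous stereocentres are present, 6R, 7S, 8S, 9S: H6 and H7 are trans (trans-fused lactone), O8 is anti to C11 along the C6–C9 backbone, and the two acyloxy groups on C8 and C9 are syn (threo). The sensitive groups are the methylene lactone (a Michael acceptor that also isomerises to the endocyclic butenolide with base), the two angelates (Z-enoates that go over to tiglates under nucleophilic or basic acylation conditions and that can migrate if a neighbouring hydroxyl is free), the free acrylic acid and the allylic lactone C6–O bond. The synthesis is hard because a ten-membered ring with two geometrically defined trisubstituted alkenes has to be closed next to a dense stereotetrad, and because the acid-, base- and nucleophile-sensitive groups limit what can be done late. The feature on which the plan rests is the pattern C6–O, C7–C11, C8–O. It is exactly what remains when an acetate carbanion held on the C6 oxygen opens a C7–C8 epoxide at C7, so one asymmetric epoxidation can control C6, C7 and C8 together. C9 is then the only stereocentre left to the ring closure.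

## Retrosynthetic reasoning

C14 oxidation level (32 ⇐ 31 ⇐ 30 ⇐ 29). No skeletal bond is cut first. The carboxylic acid is traced back through enal 31 and allylic alcohol 30 to the silyl ether 29. A free acid or an acrylate on C10 would be a second Michael acceptor during the carbanion step and the metal-mediated ring closure; a silylated allylic alcohol is inert there. The forward steps have to remove one silyl group and oxidise a primary allylic alcohol twice without touching angelates or the methylene lactone.

Angelates (29 ⇐ 26 + 27). The two ester C–O bonds at O8 and O9 are cut. Both acyl groups are the same, so they are put on together, from two molecules of angelic acid 27 onto diol 26. They go on late, because they isomerise easily and because a mono-ester next to a free hydroxyl would invite acyl shifts. The forward reaction must acylate two hindered secondary hydroxyls with retention of the Z geometry.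

Ten-membered ring (26 ⇐ 25 ⇐ 24). The ring is cut at C9–C10. C10 is sp2 and can carry a halogen whose geometry is fixed beforehand and kept in the bond formation; C9 is a carbinol, so a carbonyl addition creates the hydroxyl that is needed anyway. Cutting C5–C6 instead would create C6, and with it the lactone fusion, in the macrocyclisation; cutting C2–C3 would leave no functional handle. What is gained is the open-chain aldehyde 24, in which C6, C7 and C8 are already settled. The forward Nozaki–Hiyama–Kishi closure has to form a ten-membered ring, keep the C1=C10 geometry and deliver 9S.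

Functional-group adjustments (24 ⇐ 23 ⇐ 22 ⇐ 21). The C9 aldehyde comes from the primary alcohol 23, this from the PMB ether 22, and the C8 hydroxyl of 21 is masked as a triethylsilyl ether that can later be removed in the presence of the C14 silyl ether.

Lactone annulation and methylene (21 ⇐ 18 + 19). Two bonds are cut: C11=C13, back to a phosphonate carbanion and formaldehyde 19, and C7–C11, with the C8 oxygen returned to an epoxide bridging C7 and C8. The cut is made here because it is stereospecific: backside opening of a trans-epoxide whose oxygen is anti to C6–O gives the trans lactone and the C8 carbinol with no further control element. It also delivers the methylene group through a stabilised carbanion instead of a lactone enolate. The forward reaction needs attack at C7 (five-membered ring) and not at C8, through carbon and not through oxygen.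

Ester (18 ⇐ 16 + 17). The C6–O acyl bond is cut to epoxy alcohol 16 and diethylphosphonoacetic acid 17; the forward esterification must leave the epoxide alone.

Epoxide (16 ⇐ 15). Removing the epoxide oxygen gives the racemic bis-allylic alcohol 15. A Sharpless epoxidation run as a kinetic resolution selects one enantiomer of 15 and, within it, the E-disubstituted C7=C8 alkene, and sets C6, C7 and C8 in one operation.

Carbinol–alkenyl bond (15 ⇐ 14 ⇐ 13 ⇐ 8 + 10; 10 ⇐ 9). Cutting C6–C7 gives enal 8 and the terminal alkyne 10, used as its E-alkenyl metal derivative; 14 and 13 differ from 15 only in the state of C14 (free alcohol, methyl ester). The C7–C9 unit comes from prop-2-yn-1-ol 9. The forward addition must be 1,2 to a Z-enal and tolerate an ester and an alkenyl iodide.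

Iodoalkene (8 ⇐ 7 ⇐ 6 ⇐ 3 + 4). C1=C10 is cut by a Wittig disconnection to aldehyde 3 and ylide 4, which is iodinated to 5 before use. This places iodine and the C14 carbon on C10 in one step, with iodine cis to C2 as the ring closure later requires.

Starting terpene (3 ⇐ 2 ⇐ 1). Aldehyde 3 is what is left of neryl acetate 1 after oxidative removal of the terminal isopropylidene group through epoxide 2. Compound 1 supplies C1–C6, C15 and the Z geometry of C4=C5.

## Alternatives that were turned down

Alternative 1: The ring is cut at C5–C6 and the lactone at O–C12, which leads to the open-chain iodo aldehyde A2 (Z-alkenyl iodide at C5, aldehyde at C6, the C11–C12 arm as a methyl ester on C7, silyl ethers on O8 and O9, C14 as a tert-butyl ester). Forward, CrCl2 with catalytic NiCl2 would turn the iodide into an alkenylchromium that adds to the aldehyde and closes the carbocycle; the C6 alkoxide would then acylate itself with the methyl ester to give the bicyclic lactone A1. In its favour, two rings form in one flask, C8 and C9 are set before the ring closure, and C14 is at its final oxidation level early. On these three points it is stronger than the chosen route, which leaves C9 to the macrocyclisation and oxidises C14 at the end. Against it, C6 is created in the ring closure, next to an α-branched aldehyde whose C7–H is acidic. Nothing stereospecific decides between the trans and the cis lactone. A1 also lacks C13, so the methylene group would have to be added through a lactone enolate with strong base in a molecule that holds a tert-butyl acrylate and two β-silyloxy groups. The C7–C9 triad would need separate stereoselective steps. The chosen strategy offers in exchange one catalytic epoxidation for C6–C8, a stereospecific trans-lactone closure and a methylene group made without strong base.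

Alternative 2: The C2–C3 bond of the ten-membered ketone A3 is cut and a C5–C10 bond restored, which leads to the cyclohexanol A4 carrying a vinyl group on the carbinol carbon C10 and an isopropenyl group on C5. Forward, the potassium alkoxide of A4 (KH, 18-crown-6) would undergo an anionic oxy-Cope rearrangement that opens the six-membered ring to the ten-membered one. This needs no high dilution, is strongly driven, and lets C6–C9 be set on a cyclohexane with predictable substrate control; C9 is not formed in the ring-forming step. In these respects it is stronger than the chosen route. Against it, A3 is far from the target. C10 is a ketone and C1 is saturated, so the acrylic acid would need regioselective enolisation towards C1 (away from oxygenated C9), enol triflate formation and carbonylation with control of geometry. The C4=C5 geometry depends on a chair or boat transition state, and C5 and C10 of A4 are stereocentres built only to be destroyed. The lactone would still have to be made from a two-carbon arm at the alcohol level and C13 added by enolate chemistry. An enolate towards C9 could also expel the C8 oxygen. The chosen route reaches the correct oxidation pattern at C10/C14 and the finished methylene lactone with far fewer steps after its key step.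

Alternative 3: The C6–C10 bond is restored, so that the cyclodecadienone A5 comes from the cis-fused hydroazulene A6 with a tertiary hydroxyl on C6, an ester-bearing quaternary C10 and a mesylate on C1. Forward, KOC(CH3)3 would form the C6 alkoxide, which fragments (Grob) with loss of the mesylate, giving the C6 ketone and the C1=C10 acrylate. The concerted anti-periplanar fragmentation would translate the C1 configuration into the alkene geometry, the C14 ester is in place, and no dilution is needed. On alkene-geometry transfer during ring formation and on C14 it is stronger than the chosen route. Against it, A6 needs six stereocentres, three of them sacrificial. A5 is a β-silyloxy ketone with an acidic C7–H under alkoxide base, so β-elimination of O8 and epimerisation at C7 threaten. C6 would have to be set afterwards by 1,2-reduction of a flexible Z-enone, trans to C7. The lactone and C13 would again need deprotection, oxidation, lactonisation and enolate methylenation beside an acrylate. The chosen strategy avoids a base-exposed β-silyloxy ketone and sets C6 together with C7 and C8 by reagent control.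

Key step: step 12

## Remarks before the steps

Neryl acetate (the acetate of nerol) is a commercial compound and is taken as the starting material, which saves the acetylation. CIP descriptors at C7 and C8 change along the route with the substituents (epoxide, free hydroxyl, silyl ether, ester) although the spatial arrangement stays the same; the SMILES strings are authoritative.

## Steps

Step 1
Reactants: 1 neryl acetate
Product: 2 (2Z)-5-(3,3-dimethyloxiran-2-yl)-3-methylpent-2-en-1-yl acetate (racemic)
Conditions: mCPBA (1.0 equiv), NaHCO3, CH2Cl2, 0 °C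
Reagents that add atoms: 3-chloroperoxybenzoic acid, OOC(=O)c1cccc(Cl)c1
Why: Peracid (Prilezhaev) epoxidation follows alkene nucleophilicity, and the alkene next to the acetoxymethyl group is deactivated, so one equivalent should take the remote trisubstituted alkene. The new stereocentre is racemic and is removed in step 2.

Step 2
Reactants: 2 (2Z)-5-(3,3-dimethyloxiran-2-yl)-3-methylpent-2-en-1-yl acetate
Product: 3 (2Z)-3-methyl-6-oxohex-2-en-1-yl acetate
Conditions: HIO4·2H2O, THF/Et2O, 0 °C
Reagents that add atoms: none
Why: Periodic acid cleaves the trisubstituted epoxide oxidatively in one flask to the aldehyde and acetone; the Z-alkene and the acetate should be untouched at 0 °C.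

Step 3
Reactants: 3 (2Z)-3-methyl-6-oxohex-2-en-1-yl acetate; 4 methyl (triphenyl-λ5-phosphanylidene)acetate
Product: 6 methyl (2Z,6Z)-8-acetoxy-2-iodo-6-methylocta-2,6-dienoate, via iodo ylide 5 (not isolated)
Conditions: 4, NIS, CH2Cl2, −20 °C; then 3, −20 °C to rt
Reagents that add atoms: N-iodosuccinimide, O=C1CCC(=O)N1I
Why: Wittig reaction of a stabilised α-iodo ylide: C-iodination of 4, followed by deprotonation by the succinimide anion, gives 5, which should olefinate the unhindered aldehyde with the ester trans to the chain. Iodine then lies cis to C2 (2Z), the geometry later carried into the ring.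

Step 4
Reactants: 6 methyl (2Z,6Z)-8-acetoxy-2-iodo-6-methylocta-2,6-dienoate
Product: 7 methyl (2Z,6Z)-8-hydroxy-2-iodo-6-methylocta-2,6-dienoate
Conditions: K2CO3 (cat.), MeOH, 0 °C
Reagents that add atoms: none
Why: Base-catalysed methanolysis removes the acetate. Exchange at the methyl ester changes nothing, and at 0 °C with catalytic carbonate the β-alkyl iodo enoate should not add methanol.

Step 5
Reactants: 7 methyl (2Z,6Z)-8-hydroxy-2-iodo-6-methylocta-2,6-dienoate
Product: 8 methyl (2Z,6Z)-2-iodo-6-methyl-8-oxoocta-2,6-dienoate
Conditions: TEMPO (cat.), PhI(OAc)2, CH2Cl2, rt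
Reagents that add atoms: none
Why: Oxoammonium (TEMPO) oxidation of the primary allylic alcohol stops at the aldehyde and is nearly neutral, which should preserve the Z geometry of the β,β-disubstituted enal.

Step 6
Reactants: 9 prop-2-yn-1-ol
Product: 10 1-methoxy-4-[(prop-2-yn-1-yloxy)methyl]benzene
Conditions: NaH, 4-methoxybenzyl chloride, n-Bu4NI (cat.), THF, 0 °C to rt
Reagents that add atoms: 4-methoxybenzyl chloride, COc1ccc(CCl)cc1
Why: Williamson ether synthesis on a primary alkoxide with a benzylic chloride; the alkyne C–H is much less acidic than the hydroxyl and stays untouched with one equivalent of base.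

Step 7
Reactants: 10 1-methoxy-4-[(prop-2-yn-1-yloxy)methyl]benzene; 8 methyl (2Z,6Z)-2-iodo-6-methyl-8-oxoocta-2,6-dienoate
Product: 13 methyl (2Z,6Z,9E)-8-hydroxy-2-iodo-11-[(4-methoxyphenyl)methoxy]-6-methylundeca-2,6,9-trienoate (racemic), via alkenylzirconocene chloride 11 (not isolated), via alkenyl(methyl)zinc 12 (not isolated)
Conditions: 10, Cp2Zr(H)Cl, CH2Cl2, rt; Me2Zn, −65 °C; then 8, 0 °C
Reagents that add atoms: none
Why: Hydrozirconation of the terminal alkyne is syn with the metal at the terminus, which fixes the E geometry; zirconium-to-zinc exchange gives a reagent that should add 1,2 to the enal and ignore the ester and the alkenyl iodide. The C6 carbinol forms racemic and is resolved in step 10.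

Step 8
Reactants: 13 methyl (2Z,6Z,9E)-8-hydroxy-2-iodo-11-[(4-methoxyphenyl)methoxy]-6-methylundeca-2,6,9-trienoate
Product: 14 (2Z,6Z,9E)-2-iodo-11-[(4-methoxyphenyl)methoxy]-6-methylundeca-2,6,9-triene-1,8-diol (racemic)
Conditions: i-Bu2AlH (3.5 equiv), CH2Cl2, −78 °C; aqueous sodium potassium tartrate
Reagents that add atoms: none
Why: Hydride reduction of the conjugated methyl ester to the allylic alcohol at −78 °C should spare the alkenyl iodide; the free C6 hydroxyl only consumes one equivalent as its aluminium alkoxide.

Step 9
Reactants: 14 (2Z,6Z,9E)-2-iodo-11-[(4-methoxyphenyl)methoxy]-6-methylundeca-2,6,9-triene-1,8-diol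
Product: 15 (2E,5Z,9Z)-11-[(tert-butyldimethylsilyl)oxy]-10-iodo-1-[(4-methoxyphenyl)methoxy]-6-methylundeca-2,5,9-trien-4-ol (racemic)
Conditions: TBSCl (1.05 equiv), imidazole, CH2Cl2, −20 to 0 °C
Reagents that add atoms: tert-butyldimethylsilyl chloride, CC(C)(C)[Si](C)(C)Cl
Why: Silylation should discriminate the unhindered primary hydroxyl from the secondary bis-allylic one on steric grounds.

Step 10
Reactants: 15 (2E,5Z,9Z)-11-[(tert-butyldimethylsilyl)oxy]-10-iodo-1-[(4-methoxyphenyl)methoxy]-6-methylundeca-2,5,9-trien-4-ol (racemic)
Product: 16 (1R,2Z,6Z)-8-[(tert-butyldimethylsilyl)oxy]-7-iodo-1-[(2R,3R)-3-{[(4-methoxyphenyl)methoxy]methyl}oxiran-2-yl]-3-methylocta-2,6-dien-1-ol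
Conditions: Ti(OiPr)4 (0.2 equiv), D-(−)-diisopropyl tartrate (0.25 equiv), t-BuOOH (0.6 equiv), 4 Å molecular sieves, CH2Cl2, −20 °C
Reagents that add atoms: tert-butyl hydroperoxide, CC(C)(C)OO
Why: Sharpless asymmetric epoxidation as a kinetic resolution: with the D-(−)-tartrate the (S)-enantiomer of 15 should be epoxidised at its E-disubstituted C7=C8 alkene on the face that gives the anti (erythro) epoxy alcohol, so that C6 (R), C7 (R) and C8 (R) are set together. In this enantiomer the C4=C5 alkene is the mismatched one and carries a cis substituent (C3), both of which slow its epoxidation. The (R)-enantiomer is left behind and is separated.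

Step 11
Reactants: 16 epoxy alcohol; 17 (diethoxyphosphoryl)acetic acid
Product: 18 (1R,2Z,6Z)-8-[(tert-butyldimethylsilyl)oxy]-7-iodo-1-[(2R,3R)-3-{[(4-methoxyphenyl)methoxy]methyl}oxiran-2-yl]-3-methylocta-2,6-dien-1-yl (diethoxyphosphoryl)acetate
Conditions: DCC, DMAP (cat.), CH2Cl2, 0 °C to rt
Reagents that add atoms: none
Why: Steglich esterification acylates the secondary hydroxyl under neutral conditions, so the neighbouring epoxide and the allylic C6–O bond should not be disturbed.

Step 12
Reactants: 18 epoxy phosphonoacetate; 19 formaldehyde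
Product: 21 (4R,5R)-5-[(1Z,5Z)-7-[(tert-butyldimethylsilyl)oxy]-6-iodo-2-methylhepta-1,5-dien-1-yl]-4-[(1S)-1-hydroxy-2-[(4-methoxyphenyl)methoxy]ethyl]-3-methylideneoxolan-2-one, via α-phosphono lactone 20 (not isolated)
Conditions: NaH (1.1 equiv), THF, 0 to 40 °C; then (CH2O)n, rt
Reagents that add atoms: paraformaldehyde (source of 19), monomer unit C=O
Why: NaH removes the only acidic C–H (C11, between phosphoryl and ester), and the carbanion attacks C7 from the side opposite the epoxide oxygen, forming C7–C11 and closing the lactone ring (O, C6, C7, C11, C12) to give 20. The closure is 5-exo-tet at the epoxide, because the breaking C7–O bond lies outside the new ring; attack at C8 would be the 6-endo mode, in which the short tether cannot bring C11 collinear with the C8–O bond. With respect to the carbanion the closure is of the enolate-endo kind, so C11 cannot stay coplanar with the ring ester in the transition state; the phosphoryl group keeps the charge stabilised while C11 pyramidalises towards C7, which is why a phosphonate is used and why gentle warming is foreseen. The closest known reaction types are the intramolecular opening of epoxides by stabilised ester carbanions and the Horner–Wadsworth–Emmons methylenation of α-phosphono lactones with formaldehyde, run here one after the other in one flask. C7 is the one new stereocentre and is set by inversion at the (7R)-epoxide carbon (stereospecific SN2); together with the anti relation of C6–O and the epoxide fixed in step 10 this gives the trans lactone, while C8 keeps its configuration and becomes the free carbinol. The C8 alkoxide released is quenched by the acidic C11–H of 20, which regenerates the phosphonate carbanion and keeps the alkoxide from attacking the lactone carbonyl (migration of the lactone to O8). This carbanion adds to 19 and loses diethyl phosphate to give the C11=C13 methylene group, so only one equivalent of base is consumed and no strong base meets the finished methylene lactone. The step needs C- over O-alkylation of the ambident anion and C7 over C8 attack; the carbon-centred phosphonate carbanion, the sodium ion held at the epoxide oxygen and the five-membered ring preference are what should secure both.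

Step 13
Reactants: 21 methylene lactone alcohol
Product: 22 (4S,5R)-5-[(1Z,5Z)-7-[(tert-butyldimethylsilyl)oxy]-6-iodo-2-methylhepta-1,5-dien-1-yl]-4-[(1S)-2-[(4-methoxyphenyl)methoxy]-1-[(triethylsilyl)oxy]ethyl]-3-methylideneoxolan-2-one
Conditions: TESOTf, 2,6-lutidine, CH2Cl2, −78 °C
Reagents that add atoms: triethylsilyl trifluoromethanesulfonate, CC[Si](CC)(CC)OS(=O)(=O)C(F)(F)F
Why: A silyl triflate with a hindered, non-nucleophilic pyridine base should silylate the secondary C8 hydroxyl at low temperature without conjugate addition to the methylene lactone.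

Step 14
Reactants: 22 triethylsilyl ether
Product: 23 (4S,5R)-5-[(1Z,5Z)-7-[(tert-butyldimethylsilyl)oxy]-6-iodo-2-methylhepta-1,5-dien-1-yl]-4-[(1S)-2-hydroxy-1-[(triethylsilyl)oxy]ethyl]-3-methylideneoxolan-2-one
Conditions: DDQ, CH2Cl2/pH 7 buffer, 0 °C
Reagents that add atoms: none
Why: Oxidative cleavage of the PMB ether by DDQ (benzylic hydride abstraction, hydrolysis of the oxocarbenium ion) is neutral and should leave silyl ethers, alkenyl iodide and lactone intact.

Step 15
Reactants: 23 primary alcohol
Product: 24 (4S,5R)-5-[(1Z,5Z)-7-[(tert-butyldimethylsilyl)oxy]-6-iodo-2-methylhepta-1,5-dien-1-yl]-3-methylidene-4-[(1S)-2-oxo-1-[(triethylsilyl)oxy]ethyl]oxolan-2-one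
Conditions: Dess–Martin periodinane, NaHCO3, CH2Cl2, 0 °C
Reagents that add atoms: none
Why: Buffered Dess–Martin oxidation gives the α-silyloxy aldehyde without base, so C8 should not epimerise; the aldehyde is used at once.

Step 16
Reactants: 24 aldehyde
Product: 25 (3aS,4S,5S,6Z,10Z,11aR)-6-{[(tert-butyldimethylsilyl)oxy]methyl}-5-hydroxy-10-methyl-3-methylidene-4-[(triethylsilyl)oxy]-3a,4,5,8,9,11a-hexahydrocyclodeca[b]furan-2(3H)-one
Conditions: CrCl2 (10 equiv), NiCl2 (2 mol %), degassed DMSO (0.002 M), rt
Reagents that add atoms: none
Why: Intramolecular Nozaki–Hiyama–Kishi reaction: zerovalent nickel, formed from NiCl2 by divalent chromium, inserts into the C10–I bond with retention, and the alkenyl group passes to trivalent chromium and adds only to the aldehyde, closing the ten-membered ring at C9–C10. The two ring-cis alkenes and the lactone shorten the chain, which should favour closure at high dilution. C9 is formed here under the influence of the C8 silyloxy group and the ring conformation; the 9S alcohol (O8 and O9 syn) is the one needed.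

Step 17
Reactants: 25 ten-membered alcohol
Product: 26 (3aR,4S,5S,6Z,10Z,11aR)-6-{[(tert-butyldimethylsilyl)oxy]methyl}-4,5-dihydroxy-10-methyl-3-methylidene-3a,4,5,8,9,11a-hexahydrocyclodeca[b]furan-2(3H)-one
Conditions: PPTS, MeOH/CH2Cl2, 0 °C
Reagents that add atoms: none
Why: Acid-catalysed methanolysis should cleave the triethylsilyl ether much faster than the bulkier tert-butyldimethylsilyl ether, which frees only the C8 hydroxyl.

Step 18
Reactants: 26 diol; 27 angelic acid [(2Z)-2-methylbut-2-enoic acid] (two molecules are consumed, one per hydroxyl)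
Product: 29 (3aS,4S,5S,6Z,10Z,11aR)-6-{[(tert-butyldimethylsilyl)oxy]methyl}-10-methyl-3-methylidene-2-oxo-2,3,3a,4,5,8,9,11a-octahydrocyclodeca[b]furan-4,5-diyl bis[(2Z)-2-methylbut-2-enoate], via mixed anhydride 28 (not isolated)
Conditions: 27 (6 equiv), 2,4,6-trichlorobenzoyl chloride (6 equiv), Et3N, toluene, rt; then 26, 80 °C
Reagents that add atoms: angelic acid (the second molecule of 27, for the second hydroxyl), C/C=C(/C)C(=O)O
Why: Yamaguchi esterification: the mixed anhydride 28 is attacked at the less hindered angeloyl carbonyl, and running it in toluene without a nucleophilic catalyst should avoid the addition–elimination path that turns angelates into tiglates. An excess of 28 acylates both hydroxyls in one operation, each with its own molecule of 27, so no mono-ester is left to migrate.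

Step 19
Reactants: 29 bis-angelate silyl ether
Product: 30 (3aS,4S,5S,6Z,10Z,11aR)-6-(hydroxymethyl)-10-methyl-3-methylidene-2-oxo-2,3,3a,4,5,8,9,11a-octahydrocyclodeca[b]furan-4,5-diyl bis[(2Z)-2-methylbut-2-enoate]
Conditions: HF·pyridine, pyridine, THF, 0 °C to rt
Reagents that add atoms: none
Why: Buffered fluoride cleavage of the primary silyl ether is mildly acidic and non-nucleophilic towards carbon, so esters and the methylene lactone should survive.

Step 20
Reactants: 30 allylic alcohol
Product: 31 (3aS,4S,5S,6E,10Z,11aR)-6-formyl-10-methyl-3-methylidene-2-oxo-2,3,3a,4,5,8,9,11a-octahydrocyclodeca[b]furan-4,5-diyl bis[(2Z)-2-methylbut-2-enoate]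
Conditions: Dess–Martin periodinane, NaHCO3, CH2Cl2, 0 °C
Reagents that add atoms: none
Why: Dess–Martin oxidation of the primary allylic alcohol gives the enal; its geometry (formyl trans to C2) is the stable one, so no isomerisation is expected.

Step 21
Reactants: 31 enal
Product: 32 (3aS,4S,5S,6E,10Z,11aR)-10-methyl-3-methylidene-4,5-bis{[(2Z)-2-methylbut-2-enoyl]oxy}-2-oxo-2,3,3a,4,5,8,9,11a-octahydrocyclodeca[b]furan-6-carboxylic acid (target)
Conditions: NaClO2, NaH2PO4, 2-methyl-2-butene, t-BuOH/H2O, 0 °C to rt
Reagents that add atoms: sodium chlorite, [Na+].[O-]Cl=O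
Why: Pinnick oxidation converts the enal into the acid at about pH 4, and the alkene scavenger takes up the hypochlorous acid, so the four alkenes and the esters should be left alone.

## Compound list

1 | neryl acetate, (2Z)-3,7-dimethylocta-2,6-dien-1-yl acetate | CC(C)=CCC/C(C)=C\COC(C)=O | starting material
2 | (2Z)-5-(3,3-dimethyloxiran-2-yl)-3-methylpent-2-en-1-yl acetate (racemic) | CC1(C)OC1CC/C(C)=C\COC(C)=O | intermediate
3 | (2Z)-3-methyl-6-oxohex-2-en-1-yl acetate | O=CCC/C(C)=C\COC(C)=O | intermediate
4 | methyl (triphenyl-λ5-phosphanylidene)acetate | COC(=O)C=P(c1ccccc1)(c1ccccc1)c1ccccc1 | starting material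
5 | methyl iodo(triphenyl-λ5-phosphanylidene)acetate (formed in the flask) | COC(=O)C(I)=P(c1ccccc1)(c1ccccc1)c1ccccc1 | intermediate
6 | methyl (2Z,6Z)-8-acetoxy-2-iodo-6-methylocta-2,6-dienoate | COC(=O)/C(I)=C/CC/C(C)=C\COC(C)=O | intermediate
7 | methyl (2Z,6Z)-8-hydroxy-2-iodo-6-methylocta-2,6-dienoate | COC(=O)/C(I)=C/CC/C(C)=C\CO | intermediate
8 | methyl (2Z,6Z)-2-iodo-6-methyl-8-oxoocta-2,6-dienoate | COC(=O)/C(I)=C/CC/C(C)=C\C=O | intermediate
9 | prop-2-yn-1-ol | C#CCO | starting material
10 | 1-methoxy-4-[(prop-2-yn-1-yloxy)methyl]benzene | C#CCOCc1ccc(OC)cc1 | intermediate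
11 | chlorobis(cyclopentadienyl)[(1E)-3-[(4-methoxyphenyl)methoxy]prop-1-en-1-yl]zirconium (formed in the flask) | COc1ccc(COC/C=C/[Zr](Cl)(C2C=CC=C2)C2C=CC=C2)cc1 | intermediate
12 | [(1E)-3-[(4-methoxyphenyl)methoxy]prop-1-en-1-yl](methyl)zinc (formed in the flask) | COc1ccc(COC/C=C/[Zn]C)cc1 | intermediate
13 | methyl (2Z,6Z,9E)-8-hydroxy-2-iodo-11-[(4-methoxyphenyl)methoxy]-6-methylundeca-2,6,9-trienoate (racemic) | COC(=O)/C(I)=C/CC/C(C)=C\C(O)/C=C/COCc1ccc(OC)cc1 | intermediate
14 | (2Z,6Z,9E)-2-iodo-11-[(4-methoxyphenyl)methoxy]-6-methylundeca-2,6,9-triene-1,8-diol (racemic) | OC/C(I)=C/CC/C(C)=C\C(O)/C=C/COCc1ccc(OC)cc1 | intermediate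
15 | (2E,5Z,9Z)-11-[(tert-butyldimethylsilyl)oxy]-10-iodo-1-[(4-methoxyphenyl)methoxy]-6-methylundeca-2,5,9-trien-4-ol (racemic) | CC(C)(C)[Si](C)(C)OC/C(I)=C/CC/C(C)=C\C(O)/C=C/COCc1ccc(OC)cc1 | intermediate
16 | (1R,2Z,6Z)-8-[(tert-butyldimethylsilyl)oxy]-7-iodo-1-[(2R,3R)-3-{[(4-methoxyphenyl)methoxy]methyl}oxiran-2-yl]-3-methylocta-2,6-dien-1-ol (6R,7R,8R in germacrane locants) | O[C@@H]([C@H]1O[C@@H]1COCc1ccc(OC)cc1)/C=C(/C)CC/C=C(/CO[Si](C)(C)C(C)(C)C)I | intermediate
17 | (diethoxyphosphoryl)acetic acid | CCOP(=O)(CC(=O)O)OCC | starting material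
18 | (diethoxyphosphoryl)acetate of 16 (6R,7R,8R) | CCOP(=O)(OCC)CC(=O)O[C@@H]([C@H]1O[C@@H]1COCc1ccc(OC)cc1)/C=C(/C)CC/C=C(/CO[Si](C)(C)C(C)(C)C)I | intermediate
19 | formaldehyde (supplied as paraformaldehyde) | C=O | starting material
20 | diethyl {(4R,5R)-5-[(1Z,5Z)-7-[(tert-butyldimethylsilyl)oxy]-6-iodo-2-methylhepta-1,5-dien-1-yl]-4-[(1S)-1-hydroxy-2-[(4-methoxyphenyl)methoxy]ethyl]-2-oxooxolan-3-yl}phosphonate (C11 epimers, formed in the flask) | CCOP(=O)(OCC)C1C(=O)O[C@H](/C=C(/C)CC/C=C(/CO[Si](C)(C)C(C)(C)C)I)[C@H]1[C@H](O)COCc1ccc(OC)cc1 | intermediate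
21 | (4R,5R)-5-[(1Z,5Z)-7-[(tert-butyldimethylsilyl)oxy]-6-iodo-2-methylhepta-1,5-dien-1-yl]-4-[(1S)-1-hydroxy-2-[(4-methoxyphenyl)methoxy]ethyl]-3-methylideneoxolan-2-one | C=C1C(=O)O[C@H](/C=C(/C)CC/C=C(/CO[Si](C)(C)C(C)(C)C)I)[C@H]1[C@H](O)COCc1ccc(OC)cc1 | intermediate
22 | (4S,5R)-5-[(1Z,5Z)-7-[(tert-butyldimethylsilyl)oxy]-6-iodo-2-methylhepta-1,5-dien-1-yl]-4-[(1S)-2-[(4-methoxyphenyl)methoxy]-1-[(triethylsilyl)oxy]ethyl]-3-methylideneoxolan-2-one | C=C1C(=O)O[C@H](/C=C(/C)CC/C=C(/CO[Si](C)(C)C(C)(C)C)I)[C@H]1[C@H](O[Si](CC)(CC)CC)COCc1ccc(OC)cc1 | intermediate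
23 | (4S,5R)-5-[(1Z,5Z)-7-[(tert-butyldimethylsilyl)oxy]-6-iodo-2-methylhepta-1,5-dien-1-yl]-4-[(1S)-2-hydroxy-1-[(triethylsilyl)oxy]ethyl]-3-methylideneoxolan-2-one | C=C1C(=O)O[C@H](/C=C(/C)CC/C=C(/CO[Si](C)(C)C(C)(C)C)I)[C@H]1[C@H](O[Si](CC)(CC)CC)CO | intermediate
24 | (4S,5R)-5-[(1Z,5Z)-7-[(tert-butyldimethylsilyl)oxy]-6-iodo-2-methylhepta-1,5-dien-1-yl]-3-methylidene-4-[(1S)-2-oxo-1-[(triethylsilyl)oxy]ethyl]oxolan-2-one | C=C1C(=O)O[C@H](/C=C(/C)CC/C=C(/CO[Si](C)(C)C(C)(C)C)I)[C@H]1[C@H](O[Si](CC)(CC)CC)C=O | intermediate
25 | (3aS,4S,5S,6Z,10Z,11aR)-6-{[(tert-butyldimethylsilyl)oxy]methyl}-5-hydroxy-10-methyl-3-methylidene-4-[(triethylsilyl)oxy]-3a,4,5,8,9,11a-hexahydrocyclodeca[b]furan-2(3H)-one | C=C1C(=O)O[C@@H]2/C=C(/C)CC/C=C(/CO[Si](C)(C)C(C)(C)C)[C@H](O)[C@@H](O[Si](CC)(CC)CC)[C@@H]12 | intermediate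
26 | (3aR,4S,5S,6Z,10Z,11aR)-6-{[(tert-butyldimethylsilyl)oxy]methyl}-4,5-dihydroxy-10-methyl-3-methylidene-3a,4,5,8,9,11a-hexahydrocyclodeca[b]furan-2(3H)-one | C=C1C(=O)O[C@@H]2/C=C(/C)CC/C=C(/CO[Si](C)(C)C(C)(C)C)[C@H](O)[C@@H](O)[C@@H]12 | intermediate
27 | angelic acid, (2Z)-2-methylbut-2-enoic acid | C/C=C(/C)C(=O)O | starting material
28 | (2Z)-2-methylbut-2-enoic 2,4,6-trichlorobenzoic anhydride (formed in the flask) | C/C=C(/C)C(=O)OC(=O)c1c(Cl)cc(Cl)cc1Cl | intermediate
29 | (3aS,4S,5S,6Z,10Z,11aR)-6-{[(tert-butyldimethylsilyl)oxy]methyl}-10-methyl-3-methylidene-2-oxo-2,3,3a,4,5,8,9,11a-octahydrocyclodeca[b]furan-4,5-diyl bis[(2Z)-2-methylbut-2-enoate] | C=C1C(=O)O[C@@H]2/C=C(/C)CC/C=C(/CO[Si](C)(C)C(C)(C)C)[C@H](OC(=O)/C(C)=C\C)[C@@H](OC(=O)/C(C)=C\C)[C@@H]12 | intermediate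
30 | (3aS,4S,5S,6Z,10Z,11aR)-6-(hydroxymethyl)-10-methyl-3-methylidene-2-oxo-2,3,3a,4,5,8,9,11a-octahydrocyclodeca[b]furan-4,5-diyl bis[(2Z)-2-methylbut-2-enoate] | C=C1C(=O)O[C@@H]2/C=C(/C)CC/C=C(/CO)[C@H](OC(=O)/C(C)=C\C)[C@@H](OC(=O)/C(C)=C\C)[C@@H]12 | intermediate
31 | (3aS,4S,5S,6E,10Z,11aR)-6-formyl-10-methyl-3-methylidene-2-oxo-2,3,3a,4,5,8,9,11a-octahydrocyclodeca[b]furan-4,5-diyl bis[(2Z)-2-methylbut-2-enoate] | C=C1C(=O)O[C@@H]2/C=C(/C)CC/C=C(/C=O)[C@H](OC(=O)/C(C)=C\C)[C@@H](OC(=O)/C(C)=C\C)[C@@H]12 | intermediate
32 | (3aS,4S,5S,6E,10Z,11aR)-10-methyl-3-methylidene-4,5-bis{[(2Z)-2-methylbut-2-enoyl]oxy}-2-oxo-2,3,3a,4,5,8,9,11a-octahydrocyclodeca[b]furan-6-carboxylic acid (6R,7S,8S,9S in germacrane locants) | C=C1C(=O)O[C@@H]2/C=C(/C)CC/C=C(/C(=O)O)[C@H](OC(=O)/C(C)=C\C)[C@@H](OC(=O)/C(C)=C\C)[C@@H]12 | target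

## Step count and least certain steps

Total step count: 21. Longest linear sequence: 20 steps (1 to 32 through steps 1–5 and 7–21); step 6 is the one-step preparation of 10.

Step 12 (key step). The most likely failure is closure through the ester oxygen of the ambident anion, which is the geometrically easier five-membered closure and would give a cyclic ketene acetal. C-attack may also be slow, because C11 must leave conjugation with the ring ester to reach C7. Lesser risks are attack at C8, transfer of the lactone to O8 if the proton shift is slow, and base-induced shift of the exocyclic alkene into the ring. The fallback sets out from 16 and changes both the carbanion and the way the methylene group is made. Esterification of 16 with 3-tert-butoxy-3-oxopropanoic acid (DCC, DMAP) would give the mixed malonate of 16, F1. Its carbanion (NaH, THF) stays conjugated with the exocyclic tert-butyl ester while the ring ester twists, and should close to the α-(tert-butoxycarbonyl) lactone, F2. TMSOTf with 2,6-lutidine followed by aqueous work-up would remove the tert-butyl group, giving the α-carboxy lactone, F3. Aqueous formaldehyde and Et2NH, then warming with NaOAc/AcOH, would effect the decarboxylative Mannich methylenation, and the route is rejoined at 21.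

Step 16. Three things can go wrong: intermolecular coupling instead of ring closure, loss of iodine by protonation of the alkenylmetal, and above all poor control of the new C9 centre. An open-chain Felkin–Anh preference of the α-silyloxy aldehyde would favour the O8/O9 anti alcohol, and only the ring conformation can overturn it. The fallback starts from 24 through the same closure and corrects C9 by reduction instead of by C–C formation. The 9-epimer of 25, F4, would be oxidised with Dess–Martin periodinane to the C9 enone, F5. Reduction with NaBH4 and CeCl3 in MeOH at −78 °C (Luche reduction) has hydride attack anti to the bulky C8 silyloxy group, which gives the syn alcohol, and the route is rejoined at 25. The low temperature is needed to keep borohydride from reducing the methylene lactone.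

Step 18. Acylation of two hindered neighbouring hydroxyls may stop at the mono-ester, which can then migrate, or may be accompanied by Z-to-E isomerisation to tiglates. The fallback sets out from 26 and builds the angelate double bonds on the substrate. Esterification with 2-(diphenoxyphosphoryl)propanoic acid (DCC, DMAP) would give the bis(phosphonopropionate), F6. A Z-selective Horner–Wadsworth–Emmons reaction of the Ando type with acetaldehyde (NaI, DBU, THF, −20 °C) would form both (2Z)-2-methylbut-2-enoates, and the route is rejoined at 29.

Step 10. A kinetic resolution cannot use more than half of the material, and competing epoxidation of the trisubstituted C4=C5 alkene or incomplete discrimination of the enantiomers would erode yield and purity. The fallback sets out from 8 and 10 and makes the carbinol enantioselectively. The addition of step 7 would be run with a chiral amino alcohol ligand such as 3-exo-morpholinoisoborneol, its enantiomer chosen to deliver the S carbinol, giving the (S)-ester, F7. Reduction with i-Bu2AlH would give the (S)-diol, F8, and silylation as in step 9 the (S)-silyl ether, F9. Epoxidation with the same D-(−)-tartrate system would then be a matched directed epoxidation of all the material, and the route is rejoined at 16.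

Step 17. The secondary triethylsilyl ether sits in a crowded position while the other silyl ether is primary and allylic, so the rate difference may be too small and both may be lost. The fallback sets out from 25. HF·pyridine in THF at rt would remove both silyl groups to give the triol, F10; TBSCl and imidazole in CH2Cl2 at −40 °C would then silylate only the primary allylic hydroxyl, and the route is rejoined at 26.

## Further compounds

F1 | step 12 | tert-butyl malonate of 16 (mixed malonate, 6R,7R,8R) | CC(C)(C)OC(=O)CC(=O)O[C@@H]([C@H]1O[C@@H]1COCc1ccc(OC)cc1)/C=C(/C)CC/C=C(/CO[Si](C)(C)C(C)(C)C)I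
F2 | step 12 | tert-butyl (4R,5R)-5-[(1Z,5Z)-7-[(tert-butyldimethylsilyl)oxy]-6-iodo-2-methylhepta-1,5-dien-1-yl]-4-[(1S)-1-hydroxy-2-[(4-methoxyphenyl)methoxy]ethyl]-2-oxooxolane-3-carboxylate | CC(C)(C)OC(=O)C1C(=O)O[C@H](/C=C(/C)CC/C=C(/CO[Si](C)(C)C(C)(C)C)I)[C@H]1[C@H](O)COCc1ccc(OC)cc1
F3 | step 12 | (4R,5R)-5-[(1Z,5Z)-7-[(tert-butyldimethylsilyl)oxy]-6-iodo-2-methylhepta-1,5-dien-1-yl]-4-[(1S)-1-hydroxy-2-[(4-methoxyphenyl)methoxy]ethyl]-2-oxooxolane-3-carboxylic acid | OC(=O)C1C(=O)O[C@H](/C=C(/C)CC/C=C(/CO[Si](C)(C)C(C)(C)C)I)[C@H]1[C@H](O)COCc1ccc(OC)cc1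
F4 | step 16 | 9-epimer of 25 (9R alcohol) | C=C1C(=O)O[C@@H]2/C=C(/C)CC/C=C(/CO[Si](C)(C)C(C)(C)C)[C@@H](O)[C@@H](O[Si](CC)(CC)CC)[C@@H]12
F5 | step 16 | C9 ketone (enone) derived from 25 | C=C1C(=O)O[C@@H]2/C=C(/C)CC/C=C(/CO[Si](C)(C)C(C)(C)C)C(=O)[C@@H](O[Si](CC)(CC)CC)[C@@H]12
F6 | step 18 | bis[2-(diphenoxyphosphoryl)propanoate] of 26 | C=C1C(=O)O[C@@H]2/C=C(/C)CC/C=C(/CO[Si](C)(C)C(C)(C)C)[C@H](OC(=O)C(C)P(=O)(Oc3ccccc3)Oc3ccccc3)[C@@H](OC(=O)C(C)P(=O)(Oc3ccccc3)Oc3ccccc3)[C@@H]12
F7 | step 10 | (S)-enantiomer of 13 | COC(=O)/C(I)=C/CC/C(C)=C\[C@@H](O)/C=C/COCc1ccc(OC)cc1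
F8 | step 10 | (S)-enantiomer of 14 | OC/C(I)=C/CC/C(C)=C\[C@@H](O)/C=C/COCc1ccc(OC)cc1
F9 | step 10 | (S)-enantiomer of 15 | CC(C)(C)[Si](C)(C)OC/C(I)=C/CC/C(C)=C\[C@@H](O)/C=C/COCc1ccc(OC)cc1
F10 | step 17 | 8,9,14-triol from 25 | C=C1C(=O)O[C@@H]2/C=C(/C)CC/C=C(/CO)[C@H](O)[C@@H](O)[C@@H]12
A1 | alternative 1 | bicyclic lactone without C13, C14 tert-butyl ester, silyl ethers on O8 and O9 | C1C(=O)O[C@@H]2/C=C(/C)CC/C=C(/C(=O)OC(C)(C)C)[C@H](O[Si](C)(C)C(C)(C)C)[C@@H](O[Si](C)(C)C(C)(C)C)[C@@H]12
A2 | alternative 1 | open-chain Z-alkenyl iodide (C5) with C6 aldehyde and C12 methyl ester | COC(=O)C[C@@H](C=O)[C@H](O[Si](C)(C)C(C)(C)C)[C@@H](O[Si](C)(C)C(C)(C)C)/C(C(=O)OC(C)(C)C)=C\CC/C(C)=C\I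
A3 | alternative 2 | ten-membered C10 ketone with Z C4=C5, acetonide on O8/O9, PMB ether on O6 | COc1ccc(CO[C@@H]2/C=C(/C)CCCC(=O)[C@@H]3OC(C)(C)O[C@H]3[C@H]2CCO[Si](C)(C)C(C)(C)C)cc1
A4 | alternative 2 | cyclohexanol with vinyl on C10 and isopropenyl on C5 (configuration at C5 and C10 left open) | C=CC1(O)C(C(C)=C)[C@@H](OCc2ccc(OC)cc2)[C@H](CCO[Si](C)(C)C(C)(C)C)[C@@H]2OC(C)(C)O[C@@H]12
A5 | alternative 3 | cyclodecadienone with C6 ketone, both ring-cis alkenes and C14 tert-butyl ester | O=C1/C=C(/C)CC/C=C(/C(=O)OC(C)(C)C)[C@H](O[Si](C)(C)C(C)(C)C)[C@@H](O[Si](C)(C)C(C)(C)C)[C@H]1CCOCc1ccc(OC)cc1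
A6 | alternative 3 | cis-fused hydroazulene hydroxy mesylate (configuration at C1, C6 and C10 left open) | CS(=O)(=O)OC1CCC(C)=CC2(O)[C@H](CCOCc3ccc(OC)cc3)[C@H](O[Si](C)(C)C(C)(C)C)[C@@H](O[Si](C)(C)C(C)(C)C)C12C(=O)OC(C)(C)C
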